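**Retrosynthetic overview**
1. Oxolane numbering: O1, C2 (CH2), C3 (CH bearing the carbinol), C4 (CH–CH3), C5 (CH–aryl). The ring is disconnected at C2–C3: an α-alkoxymethyl carbanion on O1, released from a tributylstannylmethyl ether by tin–lithium exchange, opens a cis-oxirane built from C3, the carbinol carbon and the future hydroxyl oxygen.
2. Enabling feature: C2 is a methylene bound to the ring oxygen O1 (so it can be an α-alkoxy carbanion), and C3 is vicinal to the benzylic C–OH. This O1–C2···C3–C(OH) array is the retron of a 5-exo carbanion/oxirane opening; the strain of the three-membered ring (O, C3, carbinol C) drives the C–C bond formation, and SN2 inversion at C3 gives the 3,4-cis ring.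
3. The stannylmethyl ether comes from O-alkylation of the epoxy alcohol; the cis-oxirane comes from hydroxyl-directed vanadium epoxidation of a Z-homoallylic alcohol.
4. The Z-alkene comes from Lindlar reduction of a diaryl alkynol, made by Sonogashira coupling after a Marshall propargylation of 3,4-dimethoxybenzaldehyde with the mesylate of (R)-but-3-yn-2-ol (this sets C4 and C5).
5. Ring order: the temporary oxirane is formed in step 5; the oxolane, the only ring built in the route, is formed last (step 7) as the oxirane is consumed. No protecting groups are used.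

Key step: step 7

Assumption: tributyl(iodomethyl)stannane (Bu3SnCH2I) is treated as a commercially available starting material.

Step 1
Reactants: 1 (2R)-but-3-yn-2-ol
Product: 2 (2R)-but-3-yn-2-yl methanesulfonate
Conditions: MsCl, Et3N, CH2Cl2, −78 → 0 °C
Reagents that add atoms: methanesulfonyl chloride, CS(=O)(=O)Cl
Why: O-sulfonylation of a secondary alcohol (mesylate formation); no bond to the stereocentre is broken, so the R configuration is retained.

Step 2
Reactants: 2 (2R)-but-3-yn-2-yl methanesulfonate; 3 3,4-dimethoxybenzaldehyde
Product: 5 (1S,2S)-1-(3,4-dimethoxyphenyl)-2-methylbut-3-yn-1-ol, via allenylzinc reagent 4 (not isolated)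
Conditions: Pd(OAc)2 (5 mol%), PPh3 (5 mol%), Et2Zn (3 equiv), THF, −78 → −20 °C; aq NH4Cl
Reagents that add atoms: none
Why: Marshall propargylation, in which zerovalent palladium displaces the mesylate anti (SN2′), Pd-to-Zn transmetalation gives the (P)-allenylzinc 4, and this adds to the aldehyde through a closed SE2′ transition state; the methyl-bearing centre is set by chirality transfer from the mesylate and the carbinol centre by the anti preference of the cyclic transition state (aryl group away from the allenyl methyl).

Step 3
Reactants: 5 (1S,2S)-1-(3,4-dimethoxyphenyl)-2-methylbut-3-yn-1-ol; 6 4-iodo-1,2-dimethoxybenzene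
Product: 7 (1S,2S)-1,4-bis(3,4-dimethoxyphenyl)-2-methylbut-3-yn-1-ol
Conditions: Pd(PPh3)2Cl2 (2 mol%), CuI (4 mol%), Et3N, THF, rt
Reagents that add atoms: none
Why: Sonogashira coupling of the terminal alkyne with the aryl iodide; the free secondary alcohol is tolerated and neither stereocentre is touched.

Step 4
Reactants: 7 (1S,2S)-1,4-bis(3,4-dimethoxyphenyl)-2-methylbut-3-yn-1-ol
Product: 8 (1S,2S,3Z)-1,4-bis(3,4-dimethoxyphenyl)-2-methylbut-3-en-1-ol
Conditions: H2 (1 atm), Pd/CaCO3 poisoned with Pb(OAc)2 (Lindlar catalyst), quinoline, EtOAc, rt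
Reagents that add atoms: none
Why: Lindlar semi-hydrogenation, in which syn delivery of H2 on the poisoned palladium surface should give the Z-alkene while quinoline suppresses over-reduction, isomerisation and benzylic C–O hydrogenolysis.

Step 5
Reactants: 8 (1S,2S,3Z)-1,4-bis(3,4-dimethoxyphenyl)-2-methylbut-3-en-1-ol
Product: 9 (1S,2R)-1-(3,4-dimethoxyphenyl)-2-[(2R,3S)-3-(3,4-dimethoxyphenyl)oxiran-2-yl]propan-1-ol
Conditions: VO(acac)2 (5 mol%), t-BuOOH (1.5 equiv, in decane), 2,6-lutidine (0.2 equiv), CH2Cl2, 0 °C
Reagents that add atoms: tert-butyl hydroperoxide, CC(C)(C)OO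
Why: Hydroxyl-directed vanadium-catalysed epoxidation of a homoallylic alcohol, in which the vanadium alkoxide delivers oxygen to the alkene face on the side of the carbinol branch while allylic 1,3-strain of the Z-alkene holds the allylic C–H in the alkene plane; the oxirane should therefore form anti to the methyl group with retention of the cis geometry (both new centres set by substrate control, matched with the anti carbinol/methyl pair), and lutidine tempers the Lewis acidity so that the electron-rich aryl oxirane survives.

Step 6
Reactants: 9 (1S,2R)-1-(3,4-dimethoxyphenyl)-2-[(2R,3S)-3-(3,4-dimethoxyphenyl)oxiran-2-yl]propan-1-ol; 10 tributyl(iodomethyl)stannane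
Product: 12 tributyl({(1S,2R)-1-(3,4-dimethoxyphenyl)-2-[(2R,3S)-3-(3,4-dimethoxyphenyl)oxiran-2-yl]propoxy}methyl)stannane, via potassium alkoxide 11 (not isolated)
Conditions: KH (1.2 equiv), THF, 0 °C; then Bu3SnCH2I (1.3 equiv), 0 °C → rt
Reagents that add atoms: none
Why: Williamson etherification, in which the potassium alkoxide 11 displaces iodide from the tin-activated primary iodide faster than it can open the oxirane, since the competing 4-exo and 5-endo openings are slow under basic conditions; no stereocentre is touched.

Step 7
Reactants: 12 tributyl({(1S,2R)-1-(3,4-dimethoxyphenyl)-2-[(2R,3S)-3-(3,4-dimethoxyphenyl)oxiran-2-yl]propoxy}methyl)stannane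
Product: 15 (R)-(3,4-dimethoxyphenyl)[(3R,4S,5S)-5-(3,4-dimethoxyphenyl)-4-methyloxolan-3-yl]methanol, via lithiomethyl ether 13 (not isolated), via lithium alkoxide 14 (not isolated)
Conditions: n-BuLi (1.2 equiv), THF, −78 °C, then −78 → −30 °C; aq NH4Cl
Reagents that add atoms: none
Why: Proposed new method: tin–lithium exchange (n-BuLi attacks tin, Bu4Sn leaves) gives the α-alkoxymethyllithium 13, whose carbanion attacks the proximal oxirane carbon from the side opposite its C–O bond; release of the oxirane strain drives the C–C bond formation and gives lithium alkoxide 14, which is protonated on work-up. The closest known reaction types are the generation of alkoxymethyllithiums from stannylmethyl ethers, the cyclisation of α-alkoxy organolithiums onto tethered alkenes to give tetrahydrofurans, and the intramolecular opening of epoxides by organolithiums formed by tin–lithium exchange; using an oxirane as the internal electrophile for an α-alkoxymethyllithium to close an oxolane is the new element. The oxolane closes in the 5-exo-tet mode by forming the C2–C3 bond. The new ring stereocentre C3 arises by SN2 inversion at the oxirane carbon, the carbinol centre keeps the configuration of the benzylic oxirane carbon because its C–O bond is not broken, and C4 and C5 are carried through unchanged, so the (2R,3S)-cis-oxirane should translate stereospecifically into the 3,4-cis ring with the R carbinol. The step needs exo attack at the non-benzylic carbon instead of 6-endo attack at the benzylic one, and cyclisation faster than [1,2]-Wittig rearrangement of the benzylic ether. Without a Lewis acid only the five-membered closure reaches the collinear SN2 geometry, and benzyloxymethyllithium-type species persist below about −30 °C without rearranging; the eclipsing of the cis-aryl group with the methyl-bearing carbon is expected to slow the closure, which is why the mixture is warmed.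

**Compound list**
1 | (2R)-but-3-yn-2-ol | C[C@@H](O)C#C | starting material
2 | (2R)-but-3-yn-2-yl methanesulfonate | C[C@@H](OS(C)(=O)=O)C#C | intermediate
3 | 3,4-dimethoxybenzaldehyde | COc1ccc(C=O)cc1OC | starting material
4 | (P)-buta-1,2-dien-1-yl(ethyl)zinc (axially chiral allenylzinc) | CC=[C@@]=C[Zn]CC | intermediate
5 | (1S,2S)-1-(3,4-dimethoxyphenyl)-2-methylbut-3-yn-1-ol | COc1ccc([C@@H](O)[C@@H](C)C#C)cc1OC | intermediate
6 | 4-iodo-1,2-dimethoxybenzene | COc1ccc(I)cc1OC | starting material
7 | (1S,2S)-1,4-bis(3,4-dimethoxyphenyl)-2-methylbut-3-yn-1-ol | COc1ccc([C@@H](O)[C@@H](C)C#Cc2ccc(OC)c(OC)c2)cc1OC | intermediate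
8 | (1S,2S,3Z)-1,4-bis(3,4-dimethoxyphenyl)-2-methylbut-3-en-1-ol | COc1ccc([C@@H](O)[C@@H](C)/C=C\c2ccc(OC)c(OC)c2)cc1OC | intermediate
9 | (1S,2R)-1-(3,4-dimethoxyphenyl)-2-[(2R,3S)-3-(3,4-dimethoxyphenyl)oxiran-2-yl]propan-1-ol | COc1ccc([C@@H](O)[C@@H](C)[C@H]2O[C@H]2c3ccc(OC)c(OC)c3)cc1OC | intermediate
10 | tributyl(iodomethyl)stannane | CCCC[Sn](CCCC)(CCCC)CI | starting material
11 | potassium (1S,2R)-1-(3,4-dimethoxyphenyl)-2-[(2R,3S)-3-(3,4-dimethoxyphenyl)oxiran-2-yl]propan-1-olate | COc1ccc([C@@H]([O-])[C@@H](C)[C@H]2O[C@H]2c3ccc(OC)c(OC)c3)cc1OC.[K+] | intermediate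
12 | tributyl({(1S,2R)-1-(3,4-dimethoxyphenyl)-2-[(2R,3S)-3-(3,4-dimethoxyphenyl)oxiran-2-yl]propoxy}methyl)stannane | COc1ccc([C@@H](OC[Sn](CCCC)(CCCC)CCCC)[C@@H](C)[C@H]2O[C@H]2c3ccc(OC)c(OC)c3)cc1OC | intermediate
13 | ({(1S,2R)-1-(3,4-dimethoxyphenyl)-2-[(2R,3S)-3-(3,4-dimethoxyphenyl)oxiran-2-yl]propoxy}methyl)lithium | COc1ccc([C@@H](OC[Li])[C@@H](C)[C@H]2O[C@H]2c3ccc(OC)c(OC)c3)cc1OC | intermediate
14 | lithium (R)-(3,4-dimethoxyphenyl)[(3R,4S,5S)-5-(3,4-dimethoxyphenyl)-4-methyloxolan-3-yl]methanolate | COc1ccc([C@H]2OC[C@H]([C@@H](O[Li])c3ccc(OC)c(OC)c3)[C@@H]2C)cc1OC | intermediate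
15 | (R)-(3,4-dimethoxyphenyl)[(3R,4S,5S)-5-(3,4-dimethoxyphenyl)-4-methyloxolan-3-yl]methanol | COc1ccc([C@H]2OC[C@H]([C@@H](O)c3ccc(OC)c(OC)c3)[C@@H]2C)cc1OC | target

**Step count and risks**
Total steps: 7. Longest linear sequence: 7 steps (1 → 2 → 5 → 7 → 8 → 9 → 12 → 15).

Step 7 (proposed new method). What may go wrong: [1,2]-Wittig rearrangement of the benzylic α-alkoxymethyllithium before it cyclises, slow closure because the cis-aryl group eclipses the methyl-bearing carbon in the SN2 geometry, or competing 6-endo attack at the benzylic oxirane carbon. The fallback uses known chemistry and sets out from epoxy alcohol 9. Its sodium alkoxide (NaH, THF–DMF, 0 °C) would be alkylated with chloromethyl phenyl sulfide and NaI to the phenylsulfanylmethyl ether F1. Oxidation at sulfur with buffered mCPBA (NaHCO3, CH2Cl2, 0 °C) would give the phenylsulfonylmethyl ether F2. Deprotonation next to the sulfone (n-BuLi, THF, −78 → 0 °C) would give a sulfone-stabilised carbanion that does not undergo Wittig rearrangement and can be warmed; it would open the oxirane in the same 5-exo sense (sulfone-carbanion epoxide cyclisation) to the 2-(phenylsulfonyl)oxolane F3, formed as both epimers at C2. Reductive desulfonylation with sodium amalgam (Na/Hg, Na2HPO4, MeOH, −20 °C) would bring the route back at target 15.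

Step 5. What may go wrong: opening of the electron-rich benzylic oxirane on the Lewis-acidic vanadium centre by the neighbouring hydroxyl (5-endo closure to a hydroxy-oxolane) or its rearrangement to a ketone, and erosion of facial selectivity if direction by the hydroxyl is incomplete. The fallback sets out from alkenol 8 and returns at epoxy alcohol 9. It replaces substrate-directed metal catalysis by catalyst control: a carbohydrate-derived chiral ketone of the oxazolidinone type developed for cis-β-substituted styrenes, with Oxone (KHSO5) in buffered MeCN–dimethoxymethane–water at about pH 10 and 0 °C. The concerted dioxirane oxygen transfer keeps the cis geometry, no Lewis acid is present, and the antipode of the ketone that attacks the required alkene face would be chosen. This fallback makes no new compound (F0).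

Step 6. What may go wrong: attack of the potassium alkoxide on the oxirane (4-exo to an oxetane or 5-endo at the benzylic carbon), or base-induced decomposition, competing with O-alkylation. The fallback sets out from alkenol 8 and introduces the tin handle before the oxirane exists: KH and Bu3SnCH2I in THF would give the Z-alkenyl stannylmethyl ether F4. F4 would then be epoxidised under the catalyst-controlled dioxirane conditions described for step 5; here the catalyst has to override the steric preference of the substrate, since no hydroxyl is left to direct. The route is rejoined at stannylmethyl ether 12.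

**Further compounds**
F1 | step 7 | ({(1S,2R)-1-(3,4-dimethoxyphenyl)-2-[(2R,3S)-3-(3,4-dimethoxyphenyl)oxiran-2-yl]propoxy}methyl)(phenyl)sulfane | COc1ccc([C@@H](OCSc4ccccc4)[C@@H](C)[C@H]2O[C@H]2c3ccc(OC)c(OC)c3)cc1OC
F2 | step 7 | ({(1S,2R)-1-(3,4-dimethoxyphenyl)-2-[(2R,3S)-3-(3,4-dimethoxyphenyl)oxiran-2-yl]propoxy}methanesulfonyl)benzene | COc1ccc([C@@H](OCS(=O)(=O)c4ccccc4)[C@@H](C)[C@H]2O[C@H]2c3ccc(OC)c(OC)c3)cc1OC
F3 | step 7 | (R)-(3,4-dimethoxyphenyl)[(3S,4S,5S)-5-(3,4-dimethoxyphenyl)-4-methyl-2-(phenylsulfonyl)oxolan-3-yl]methanol, mixture of epimers at C2 | COc1ccc([C@H]2OC(S(=O)(=O)c4ccccc4)[C@H]([C@@H](O)c3ccc(OC)c(OC)c3)[C@@H]2C)cc1OC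
F0 | step 5 | none | none
F4 | step 6 | tributyl({[(1S,2S,3Z)-1,4-bis(3,4-dimethoxyphenyl)-2-methylbut-3-en-1-yl]oxy}methyl)stannane | COc1ccc([C@@H](OC[Sn](CCCC)(CCCC)CCCC)[C@@H](C)/C=C\c2ccc(OC)c(OC)c2)cc1OC
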